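**Retrosynthetic overview**

- Feature: ring B is a 2,3-dimethoxy-1,4-benzoquinone (C2′=O, C5′=O, OMe at C3′ and C4′) with a single carbon substituent, chroman C3 at C1′, and H at C6′. It sits beside ring A, a 6-hydroxy-7,8-dimethoxychroman (a p-alkoxyphenol) that would not survive an oxidant.
- Ring B is therefore built last and directly at the quinone level: C2′–C5′ come from dimethyl squarate and C1′/C6′ from a terminal alkyne. The disconnections are C1′–C2′ (thermal ring expansion) and C5′–C6′ (acetylide addition).
- The alkyne partner, the (3S)-3-ethynylchroman with its 6-OH as TBS ether, goes back through the 1,1-dibromoalkene and the aldehyde to the (3R)-chroman-3-carboxylic acid. C3 is set by asymmetric hydrogenation of the 2H-chromene-3-carboxylic acid.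
- The pyran ring comes from annulation of acrylonitrile onto a salicylaldehyde made from 2,3-dimethoxy-1,4-benzoquinone (reduction, mono-benzylation, ortho-formylation). Benzyl protects the 6-oxygen through the basic steps and is exchanged for TBS afterwards.
- Ring order: A (bought as the quinone), pyran ring (step 4), ring B (step 13), then desilylation.

Key step: step 13

Assumption: the hand of the iridium catalyst that gives the (3R)-acid is assigned in a trial run by chiral HPLC and correlation; the carbinol centre of 19 is carried as a mixture of epimers because it is destroyed in step 13.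

**Route**

Step 1
Reactants: 1 2,3-dimethoxy-1,4-benzoquinone
Product: 2 2,3-dimethoxybenzene-1,4-diol
Conditions: Na2S2O4, EtOAc/H2O, rt, under N2; used directly
Reagents that add atoms: none
Why: Dithionite reduces the quinone to the hydroquinone (two-electron quinone reduction), which frees the two phenols of ring A.

Step 2
Reactants: 2 2,3-dimethoxybenzene-1,4-diol
Product: 3 4-(benzyloxy)-2,3-dimethoxyphenol
Conditions: BnBr (0.9 equiv), K2CO3, degassed acetone, rt to 50 °C, N2; unreacted 2 recycled
Reagents that add atoms: benzyl bromide, BrCc1ccccc1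
Why: Williamson etherification of a symmetrical hydroquinone, so either hydroxyl gives the same mono-ether, and a deficit of bromide with exclusion of air should limit the bis-ether and re-oxidation.

Step 3
Reactants: 3 4-(benzyloxy)-2,3-dimethoxyphenol
Product: 5 5-(benzyloxy)-2-hydroxy-3,4-dimethoxybenzaldehyde, via salicyl alcohol 4 (not isolated)
Conditions: MgCl2, Et3N, (CH2O)n, MeCN, reflux; aq. HCl work-up
Reagents that add atoms: paraformaldehyde (formaldehyde), C=O
Why: Magnesium-mediated ortho-formylation (Casnati–Skattebøl): the magnesium phenoxide delivers formaldehyde to the only free ortho carbon to give 4, which is oxidised to the aldehyde by hydride transfer to a second formaldehyde.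

Step 4
Reactants: 5 5-(benzyloxy)-2-hydroxy-3,4-dimethoxybenzaldehyde; 6 acrylonitrile
Product: 7 6-(benzyloxy)-7,8-dimethoxy-2H-chromene-3-carbonitrile
Conditions: DABCO (0.5 equiv), neat acrylonitrile, 80 °C
Reagents that add atoms: none
Why: DABCO-mediated Baylis–Hillman-type annulation of a salicylaldehyde with acrylonitrile (C–C bond at the aldehyde carbon, conjugate closure by the phenol oxygen, loss of water) closes the pyran ring as the 2H-chromene with the nitrile carbon on C3.

Step 5
Reactants: 7 6-(benzyloxy)-7,8-dimethoxy-2H-chromene-3-carbonitrile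
Product: 9 6-(benzyloxy)-7,8-dimethoxy-2H-chromene-3-carboxylic acid, via primary amide 8 (not isolated)
Conditions: 10% aq. NaOH, EtOH, reflux; then HCl to pH 2
Reagents that add atoms: sodium hydroxide, [Na+].[OH-]; water, O
Why: Alkaline hydrolysis of the conjugated nitrile through amide 8, with benzyl and methyl ethers inert to hot hydroxide.

Step 6
Reactants: 9 6-(benzyloxy)-7,8-dimethoxy-2H-chromene-3-carboxylic acid
Product: 10 (3R)-6-(benzyloxy)-7,8-dimethoxychroman-3-carboxylic acid
Conditions: Ir(I)–spiro phosphine-oxazoline (SIPHOX-type) catalyst (1 mol %), H2 (6 bar), Et3N (0.5 equiv), MeOH, 45 °C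
Reagents that add atoms: none
Why: Carboxylate-directed iridium-catalysed asymmetric hydrogenation of a cyclic α,β-unsaturated acid, in which the chiral P,N ligand selects the face of the C3=C4 bond and so sets C3 (R in the acid, which is the spatial arrangement of the S-configured target); ee is to be checked by chiral HPLC and raised by crystallisation if needed.

Step 7
Reactants: 10 (3R)-6-(benzyloxy)-7,8-dimethoxychroman-3-carboxylic acid
Product: 11 (3R)-6-hydroxy-7,8-dimethoxychroman-3-carboxylic acid
Conditions: H2 (1 atm), 10% Pd/C, MeOH/EtOAc, rt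
Reagents that add atoms: none
Why: Palladium-catalysed hydrogenolysis of the benzyl ether; the chroman C–O bonds are alkyl aryl ether bonds that are not cleaved, and C3 is untouched.

Step 8
Reactants: 11 (3R)-6-hydroxy-7,8-dimethoxychroman-3-carboxylic acid
Product: 13 (3R)-6-(tert-butyldimethylsilyloxy)-7,8-dimethoxychroman-3-carboxylic acid, via bis-silyl compound 12 (not isolated)
Conditions: TBSCl (2.5 equiv), imidazole, DMF, rt; then THF/AcOH/H2O, rt
Reagents that add atoms: tert-butyldimethylsilyl chloride, CC(C)(C)[Si](C)(C)Cl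
Why: Imidazole-promoted silylation of phenol and acid gives 12, and the silyl ester, far more labile than the aryl silyl ether, is hydrolysed selectively by dilute acetic acid.

Step 9
Reactants: 13 (3R)-6-(tert-butyldimethylsilyloxy)-7,8-dimethoxychroman-3-carboxylic acid
Product: 14 [(3S)-6-(tert-butyldimethylsilyloxy)-7,8-dimethoxychroman-3-yl]methanol
Conditions: BH3·SMe2, THF, 0 °C to rt; MeOH quench, aqueous work-up
Reagents that add atoms: none
Why: Borane reduces the carboxylic acid chemoselectively through an acyloxyborane under non-basic conditions that leave the aryl silyl ether and C3 alone (the descriptor changes to S only because the priorities change).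

Step 10
Reactants: 14 [(3S)-6-(tert-butyldimethylsilyloxy)-7,8-dimethoxychroman-3-yl]methanol
Product: 15 (3R)-6-(tert-butyldimethylsilyloxy)-7,8-dimethoxychroman-3-carbaldehyde
Conditions: Dess–Martin periodinane, NaHCO3, CH2Cl2, 0 °C to rt; used at once without chromatography
Reagents that add atoms: none
Why: Dess–Martin oxidation under bicarbonate buffer stops at the aldehyde without acid or amine base, which matters because 15 is α-branched and β-aryloxy and therefore open to enolisation and retro-oxa-Michael ring opening.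

Step 11
Reactants: 15 (3R)-6-(tert-butyldimethylsilyloxy)-7,8-dimethoxychroman-3-carbaldehyde
Product: 16 (3S)-6-(tert-butyldimethylsilyloxy)-3-(2,2-dibromoethenyl)-7,8-dimethoxychroman
Conditions: CBr4 (2 equiv), PPh3 (2 equiv), Zn dust (2 equiv), CH2Cl2, rt (ylide preformed); then 15, 0 °C to rt
Reagents that add atoms: carbon tetrabromide, BrC(Br)(Br)Br
Why: Corey–Fuchs (Ramirez) dibromo-olefination with the zinc-generated, non-basic ylide Ph3P=CBr2 converts the aldehyde without enolisation, and the configurationally stable dibromoalkene is the point at which ee is checked.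

Step 12
Reactants: 16 (3S)-6-(tert-butyldimethylsilyloxy)-3-(2,2-dibromoethenyl)-7,8-dimethoxychroman; 17 dimethyl squarate
Product: 19 4-{[(3S)-6-(tert-butyldimethylsilyloxy)-7,8-dimethoxychroman-3-yl]ethynyl}-4-hydroxy-2,3-dimethoxycyclobut-2-en-1-one (mixture of carbinol epimers), via lithium acetylide 18 (not isolated)
Conditions: n-BuLi (2.05 equiv), THF, −78 to −20 °C; recool to −78 °C and cannulate into 17 (1.3 equiv) in THF, −78 °C; aq. NH4Cl at −78 °C
Reagents that add atoms: none
Why: The second stage of the Corey–Fuchs sequence (Br/Li exchange, Fritsch–Buttenberg–Wiechell 1,2-hydrogen shift, deprotonation) gives acetylide 18, which adds 1,2 to one of the two equivalent carbonyls of the squarate at −78 °C and forms C5′–C6′; the new carbinol centre is formed unselectively, which does not matter.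

Step 13
Reactants: 19 4-{[(3S)-6-(tert-butyldimethylsilyloxy)-7,8-dimethoxychroman-3-yl]ethynyl}-4-hydroxy-2,3-dimethoxycyclobut-2-en-1-one
Product: 22 5-[(3S)-6-(tert-butyldimethylsilyloxy)-7,8-dimethoxychroman-3-yl]-2,3-dimethoxy-1,4-benzoquinone, via enynylketene 20 (not isolated), via aryl-phenoxyl diradical 21 (not isolated)
Conditions: p-xylene (degassed, 0.01 M), reflux (138 °C), 0.5–1 h
Reagents that add atoms: none
Why: Heating opens the cyclobutenone by 4π-conrotatory electrocyclic ring opening with the C4 hydroxyl turning outward, which puts the alkynyl group cis to the ketene in 20; the ketene carbon (C2′) then bonds to the distal alkyne carbon (C1′) to give the six-membered diradical 21, and transfer of the hydroxyl hydrogen to the σ-radical carbon (C6′) gives quinone 22. This is the Moore rearrangement of 4-alkynyl-4-hydroxycyclobutenones to 1,4-benzoquinones. Ring B closes in the six-membered mode (C1′–C2′) and not in the five-membered mode that would lead to a 2-alkylidenecyclopent-4-ene-1,3-dione, because the secondary alkyl group at the alkyne terminus (chroman C3) cannot stabilise the exocyclic vinyl radical of the five-membered path. No stereocentre is formed: the carbinol centre is destroyed, so both epimers of 19 converge, and chroman C3 is a spectator that keeps its S configuration. The further selectivity needed is hydrogen transfer from the adjacent O–H and not 1,5-abstraction from chroman C2–H or C4–H; the free hydroxyl, whose loss gives the closed-shell quinone directly, together with high dilution in a non-donor solvent, should secure it.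

Step 14
Reactants: 22 5-[(3S)-6-(tert-butyldimethylsilyloxy)-7,8-dimethoxychroman-3-yl]-2,3-dimethoxy-1,4-benzoquinone
Product: 23 5-[(3S)-6-hydroxy-7,8-dimethoxychroman-3-yl]-2,3-dimethoxy-1,4-benzoquinone (CNP0302517.1)
Conditions: HF·pyridine, pyridine, THF, 0 °C to rt
Reagents that add atoms: none
Why: Fluoride cleaves the aryl Si–O bond (desilylation) under pyridine-buffered, non-redox conditions that both the methoxyquinone (a vinylogous ester) and the liberated p-alkoxyphenol tolerate.

**Compound list**

1 | 2,3-dimethoxy-1,4-benzoquinone | COC1=C(OC)C(=O)C=CC1=O | starting material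
2 | 2,3-dimethoxybenzene-1,4-diol | COc1c(O)ccc(O)c1OC | intermediate
3 | 4-(benzyloxy)-2,3-dimethoxyphenol | COc1c(O)ccc(OCc2ccccc2)c1OC | intermediate
4 | 4-(benzyloxy)-6-(hydroxymethyl)-2,3-dimethoxyphenol (formed as its magnesium salt) | COc1c(O)c(CO)cc(OCc2ccccc2)c1OC | intermediate
5 | 5-(benzyloxy)-2-hydroxy-3,4-dimethoxybenzaldehyde | COc1c(O)c(C=O)cc(OCc2ccccc2)c1OC | intermediate
6 | acrylonitrile | C=CC#N | starting material
7 | 6-(benzyloxy)-7,8-dimethoxy-2H-chromene-3-carbonitrile | N#CC1=Cc2cc(OCc3ccccc3)c(OC)c(OC)c2OC1 | intermediate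
8 | 6-(benzyloxy)-7,8-dimethoxy-2H-chromene-3-carboxamide | NC(=O)C1=Cc2cc(OCc3ccccc3)c(OC)c(OC)c2OC1 | intermediate
9 | 6-(benzyloxy)-7,8-dimethoxy-2H-chromene-3-carboxylic acid | OC(=O)C1=Cc2cc(OCc3ccccc3)c(OC)c(OC)c2OC1 | intermediate
10 | (3R)-6-(benzyloxy)-7,8-dimethoxychroman-3-carboxylic acid | OC(=O)[C@H]1COc2c(cc(OCc3ccccc3)c(OC)c2OC)C1 | intermediate
11 | (3R)-6-hydroxy-7,8-dimethoxychroman-3-carboxylic acid | OC(=O)[C@H]1COc2c(cc(O)c(OC)c2OC)C1 | intermediate
12 | tert-butyldimethylsilyl (3R)-6-(tert-butyldimethylsilyloxy)-7,8-dimethoxychroman-3-carboxylate | CC(C)(C)[Si](C)(C)OC(=O)[C@H]1COc2c(cc(O[Si](C)(C)C(C)(C)C)c(OC)c2OC)C1 | intermediate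
13 | (3R)-6-(tert-butyldimethylsilyloxy)-7,8-dimethoxychroman-3-carboxylic acid | OC(=O)[C@H]1COc2c(cc(O[Si](C)(C)C(C)(C)C)c(OC)c2OC)C1 | intermediate
14 | [(3S)-6-(tert-butyldimethylsilyloxy)-7,8-dimethoxychroman-3-yl]methanol | OC[C@H]1COc2c(cc(O[Si](C)(C)C(C)(C)C)c(OC)c2OC)C1 | intermediate
15 | (3R)-6-(tert-butyldimethylsilyloxy)-7,8-dimethoxychroman-3-carbaldehyde | O=C[C@H]1COc2c(cc(O[Si](C)(C)C(C)(C)C)c(OC)c2OC)C1 | intermediate
16 | (3S)-6-(tert-butyldimethylsilyloxy)-3-(2,2-dibromoethenyl)-7,8-dimethoxychroman | BrC(Br)=C[C@H]1COc2c(cc(O[Si](C)(C)C(C)(C)C)c(OC)c2OC)C1 | intermediate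
17 | dimethyl squarate (3,4-dimethoxycyclobut-3-ene-1,2-dione) | COC1=C(OC)C(=O)C1=O | starting material
18 | lithium [(3S)-6-(tert-butyldimethylsilyloxy)-7,8-dimethoxychroman-3-yl]ethynide | [Li]C#C[C@H]1COc2c(cc(O[Si](C)(C)C(C)(C)C)c(OC)c2OC)C1 | intermediate
19 | 4-{[(3S)-6-(tert-butyldimethylsilyloxy)-7,8-dimethoxychroman-3-yl]ethynyl}-4-hydroxy-2,3-dimethoxycyclobut-2-en-1-one (both carbinol epimers) | COC1=C(OC)C(O)(C#C[C@H]2COc3c(cc(O[Si](C)(C)C(C)(C)C)c(OC)c3OC)C2)C1=O | intermediate
20 | (3Z)-6-[(3S)-6-(tert-butyldimethylsilyloxy)-7,8-dimethoxychroman-3-yl]-4-hydroxy-2,3-dimethoxyhexa-1,3-dien-5-yn-1-one (enynylketene) | O=C=C(OC)/C(OC)=C(\C#C[C@H]1COc2c(cc(O[Si](C)(C)C(C)(C)C)c(OC)c2OC)C1)O | intermediate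
21 | 2-[(3S)-6-(tert-butyldimethylsilyloxy)-7,8-dimethoxychroman-3-yl]-4-hydroxy-5,6-dimethoxyphenoxyl-3-yl diradical | COc1c(OC)c(O)[c]c([C@H]2COc3c(cc(O[Si](C)(C)C(C)(C)C)c(OC)c3OC)C2)c1[O] | intermediate
22 | 5-[(3S)-6-(tert-butyldimethylsilyloxy)-7,8-dimethoxychroman-3-yl]-2,3-dimethoxy-1,4-benzoquinone | COC1=C(OC)C(=O)C([C@H]2COc3c(cc(O[Si](C)(C)C(C)(C)C)c(OC)c3OC)C2)=CC1=O | intermediate
23 | 5-[(3S)-6-hydroxy-7,8-dimethoxychroman-3-yl]-2,3-dimethoxy-1,4-benzoquinone (CNP0302517.1) | COC1=C(OC)C(=O)C([C@H]2COc3c(cc(O)c(OC)c3OC)C2)=CC1=O | target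

**Step count**

Total: 14 steps. Longest linear sequence: 14 steps (1 to 23); 6 and 17 are bought.

**Steps most likely to fail**

1. Step 13. The ketene may close onto the proximal alkyne carbon (five-membered mode), or the σ-radical of 21 may be quenched by 1,5-hydrogen transfer from chroman C2–H or C4–H and not from O–H, so that only part of the material reaches the quinone. The fallback replaces the diradical closure by a 6π-electrocyclisation. It sets out from aldehyde 15: Takai iodo-olefination (CrCl2, CHI3, THF) should give (3S)-6-(tert-butyldimethylsilyloxy)-3-[(E)-2-iodoethenyl]-7,8-dimethoxychroman F1. Iodine–lithium exchange (t-BuLi, −78 °C) and addition to 17 should give the 4-alkenyl-4-hydroxycyclobutenone F2. Heating F2 in toluene opens the ring to a dienylketene that closes by 6π-electrocyclisation and tautomerises to the hydroquinone F3. Oxidation of F3 with Ag2O, while ring A is still a silyl ether and inert, returns to the route at 22.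

2. Step 6. Facial discrimination may be poor, or turnover slow, on this electron-rich tetra-oxygenated chromene acid, leaving the acid with insufficient ee. The fallback is a classical resolution and sets out from 9: hydrogenation over Pd/C reduces the C3=C4 bond and removes the benzyl group in one operation to give racemic 6-hydroxy-7,8-dimethoxychroman-3-carboxylic acid F4. Crystallisation with 1-phenylethylamine is expected to give the less soluble diastereomeric salt of the (3R)-acid F5 (the amine enantiomer is chosen so that this salt crystallises). Acidification returns to the route at 11.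

3. Step 11. Aldehyde 15 may enolise or open by retro-oxa-Michael reaction while it meets the ylide and zinc bromide, which would erode the configuration at C3. The fallback avoids the aldehyde and sets out from acid 13: coupling with N,O-dimethylhydroxylamine (EDC, N-methylmorpholine) gives Weinreb amide F6, and MeMgBr gives methyl ketone F7. Kinetic deprotonation of the methyl group (LDA, −78 °C) and trapping with diethyl chlorophosphate gives enol phosphate F8. Elimination with LDA (2.2 equiv) and quench gives the terminal alkyne (3S)-6-(tert-butyldimethylsilyloxy)-3-ethynyl-7,8-dimethoxychroman F9. Deprotonation of F9 with n-BuLi (1.0 equiv) returns to the route at 18, which is added to 17 as in step 12.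

**Further compounds**

F1 | step 13 | (3S)-6-(tert-butyldimethylsilyloxy)-3-[(E)-2-iodoethenyl]-7,8-dimethoxychroman | I/C=C/[C@H]1COc2c(cc(O[Si](C)(C)C(C)(C)C)c(OC)c2OC)C1
F2 | step 13 | 4-{(E)-2-[(3S)-6-(tert-butyldimethylsilyloxy)-7,8-dimethoxychroman-3-yl]ethenyl}-4-hydroxy-2,3-dimethoxycyclobut-2-en-1-one | COC1=C(OC)C(O)(/C=C/[C@H]2COc3c(cc(O[Si](C)(C)C(C)(C)C)c(OC)c3OC)C2)C1=O
F3 | step 13 | 5-[(3S)-6-(tert-butyldimethylsilyloxy)-7,8-dimethoxychroman-3-yl]-2,3-dimethoxybenzene-1,4-diol | COc1c(O)cc([C@H]2COc3c(cc(O[Si](C)(C)C(C)(C)C)c(OC)c3OC)C2)c(O)c1OC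
F4 | step 6 | racemic 6-hydroxy-7,8-dimethoxychroman-3-carboxylic acid | OC(=O)C1COc2c(cc(O)c(OC)c2OC)C1
F5 | step 6 | 1-phenylethylammonium (3R)-6-hydroxy-7,8-dimethoxychroman-3-carboxylate (one diastereomer; the SMILES omits the configuration of the amine) | CC([NH3+])c1ccccc1.[O-]C(=O)[C@H]1COc2c(cc(O)c(OC)c2OC)C1
F6 | step 11 | (3R)-6-(tert-butyldimethylsilyloxy)-N,7,8-trimethoxy-N-methylchroman-3-carboxamide | CON(C)C(=O)[C@H]1COc2c(cc(O[Si](C)(C)C(C)(C)C)c(OC)c2OC)C1
F7 | step 11 | 1-[(3R)-6-(tert-butyldimethylsilyloxy)-7,8-dimethoxychroman-3-yl]ethan-1-one | CC(=O)[C@H]1COc2c(cc(O[Si](C)(C)C(C)(C)C)c(OC)c2OC)C1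
F8 | step 11 | 1-[(3R)-6-(tert-butyldimethylsilyloxy)-7,8-dimethoxychroman-3-yl]ethenyl diethyl phosphate | C=C(OP(=O)(OCC)OCC)[C@H]1COc2c(cc(O[Si](C)(C)C(C)(C)C)c(OC)c2OC)C1
F9 | step 11 | (3S)-6-(tert-butyldimethylsilyloxy)-3-ethynyl-7,8-dimethoxychroman | C#C[C@H]1COc2c(cc(O[Si](C)(C)C(C)(C)C)c(OC)c2OC)C1
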